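The route rests on cutting the 2,2-dimethyl-2H-pyran ring (O1, C2, C3, C4) away from the arene at C4a and C8a of the chromene. Its precursor 19 is a phenol that already holds both stereocentres, the benzofuran and a silyl-capped benzofuranol. Its only unhindered position ortho to the phenolic oxygen, para to methoxy, becomes C4a. In one operation prenal is condensed there (C4a–C4) and the resulting ortho-quinone methide closes by oxa-6π electrocyclisation (O1–C2). The tertiary carbinol is set by stereospecific lithiation–borylation of a CBS-derived carbamate, the methyl-bearing centre comes from a chiral-pool bromo alcohol, and the benzofuran from a Sonogashira annulation.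

Key step: step 15

Remark: CIP analysis of the target gives S at the tertiary carbinol and S at the methyl-bearing carbon, that is (2S,4S) in pentan-2-yl numbering; all structures below follow this.
Remark: the benzofuranol is capped as a triisopropylsilyl ether, because an aryl silyl ether ortho to an acetyl group is labile and must outlast hydrogenolysis and a warm amine acetate medium.
Remark: 6 is taken as the commercial enantiopure bromo alcohol. The dialkoxyaryl carbinols are acid-labile, so work-ups stay neutral or basic and silica is deactivated with Et3N.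

Step 1
Reactants: 1 2,4-dihydroxyacetophenone
Product: 2 1-[4-(benzyloxy)-2-hydroxyphenyl]ethan-1-one
Conditions: BnBr (1.05 equiv), K2CO3 (1.1 equiv), acetone, reflux
Reagents that add atoms: benzyl bromide, BrCc1ccccc1
Why: Williamson ether synthesis; the 2-OH is tied up in a hydrogen bond to the acetyl oxygen, so one equivalent of benzyl bromide should alkylate only the 4-OH.

Step 2
Reactants: 2 1-[4-(benzyloxy)-2-hydroxyphenyl]ethan-1-one
Product: 3 1-[4-(benzyloxy)-2-methoxyphenyl]ethan-1-one
Conditions: MeI (2 equiv), K2CO3 (2 equiv), DMF, 50 °C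
Reagents that add atoms: iodomethane, CI
Why: Williamson methylation of the remaining chelated phenol, driven by excess iodomethane in a polar aprotic solvent; no other nucleophilic site is present.

Step 3
Reactants: 3 1-[4-(benzyloxy)-2-methoxyphenyl]ethan-1-one
Product: 4 (R)-1-[4-(benzyloxy)-2-methoxyphenyl]ethan-1-ol
Conditions: (S)-2-methyl-CBS-oxazaborolidine (10 mol%), BH3·SMe2 (0.7 equiv), THF, −20 °C; MeOH quench, NaHCO3 work-up
Reagents that add atoms: none
Why: Corey–Bakshi–Shibata reduction; with the aryl group as the large substituent, the (S)-oxazaborolidine–borane complex should deliver hydride to the Si face of the ketone and so set the R carbinol centre.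

Step 4
Reactants: 4 (R)-1-[4-(benzyloxy)-2-methoxyphenyl]ethan-1-ol
Product: 5 (R)-1-[4-(benzyloxy)-2-methoxyphenyl]ethyl N,N-diisopropylcarbamate
Conditions: NaH (1.3 equiv), THF, 0 °C; iPr2NCOCl (1.3 equiv), rt to 50 °C
Reagents that add atoms: N,N-diisopropylcarbamoyl chloride, CC(C)N(C(C)C)C(Cl)=O
Why: Carbamoylation (O-acylation) of the sodium alkoxide; the C–O bond at the stereocentre is not broken, so the R configuration is kept, and the basic medium avoids ionisation of the electron-rich benzylic position.

Step 5
Reactants: 6 (R)-3-bromo-2-methylpropan-1-ol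
Product: 7 (R)-(3-bromo-2-methylpropoxy)(tert-butyl)dimethylsilane
Conditions: TBSCl (1.1 equiv), imidazole (1.5 equiv), CH2Cl2, 0 °C to rt
Reagents that add atoms: tert-butyldimethylsilyl chloride, CC(C)(C)[Si](C)(C)Cl
Why: Standard silylation of a primary alcohol; the stereocentre is not involved.

Step 6
Reactants: 7 (R)-(3-bromo-2-methylpropoxy)(tert-butyl)dimethylsilane
Product: 8 (S)-tert-butyldimethyl[2-methyl-3-(4,4,5,5-tetramethyl-1,3,2-dioxaborolan-2-yl)propoxy]silane
Conditions: B2pin2 (1.5 equiv), CuI (10 mol%), PPh3 (13 mol%), LiOMe (2 equiv), DMF, rt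
Reagents that add atoms: bis(pinacolato)diboron, CC1(C)OB(OC1(C)C)B1OC(C)(C)C(C)(C)O1
Why: Copper-catalysed borylation of a primary alkyl bromide; the methyl-bearing carbon is not a reacting centre and keeps its geometry (the descriptor changes from R to S only because CH2B ranks below CH2O).

Step 7
Reactants: 5 (R)-1-[4-(benzyloxy)-2-methoxyphenyl]ethyl N,N-diisopropylcarbamate; 8 (S)-tert-butyldimethyl[2-methyl-3-(4,4,5,5-tetramethyl-1,3,2-dioxaborolan-2-yl)propoxy]silane
Product: 10 (2S,4S)-2-[4-(benzyloxy)-2-methoxyphenyl]-5-[(tert-butyldimethylsilyl)oxy]-4-methylpentan-2-ol, via tertiary boronic ester 9 (not isolated)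
Conditions: sBuLi (1.2 equiv), Et2O, −78 °C, 1 h; then 8 (1.3 equiv), −78 °C; MgBr2 in MeOH, −78 °C to rt; then NaOH (2 M), H2O2 (30%), THF, 0 °C to rt
Reagents that add atoms: hydrogen peroxide, OO
Why: Lithiation–borylation of a secondary benzylic carbamate followed by oxidation: carbamate-directed deprotonation gives a configurationally stable benzylic organolithium that is borylated with retention, the boronate complex rearranges by stereospecific 1,2-migration of the CH2 group anti to the leaving carbamate, and C–B oxidation is retentive, so the R carbamate should give the 2S carbinol while C4 is carried over unchanged from 8.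

Step 8
Reactants: 10 (2S,4S)-2-[4-(benzyloxy)-2-methoxyphenyl]-5-[(tert-butyldimethylsilyl)oxy]-4-methylpentan-2-ol
Product: 11 (2S,4S)-4-[4-(benzyloxy)-2-methoxyphenyl]-2-methylpentane-1,4-diol
Conditions: TBAF (1.2 equiv), THF, 0 °C to rt
Reagents that add atoms: none
Why: Fluoride cleavage of a primary silyl ether; the medium is basic, which the acid-sensitive tertiary benzylic alcohol and the benzyl ether tolerate.

Step 9
Reactants: 11 (2S,4S)-4-[4-(benzyloxy)-2-methoxyphenyl]-2-methylpentane-1,4-diol
Product: 13 (3S,5S)-5-[4-(benzyloxy)-2-methoxyphenyl]-3,5-dimethyloxolan-2-ol (mixture at C2), via hydroxy aldehyde 12 (not isolated)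
Conditions: 2-iodoxybenzoic acid (1.3 equiv), DMSO, rt
Reagents that add atoms: none
Why: Oxidation of a 1,4-diol with 2-iodoxybenzoic acid, which is known to stop at the lactol: only the primary hydroxyl can be oxidised, and the tertiary hydroxyl traps the aldehyde as the 5-membered hemiacetal (5-exo-trig) without acid.

Step 10
Reactants: 13 (3S,5S)-5-[4-(benzyloxy)-2-methoxyphenyl]-3,5-dimethyloxolan-2-ol
Product: 14 (2S,4S)-2-[4-(benzyloxy)-2-methoxyphenyl]-4-methylhex-5-yn-2-ol
Conditions: dimethyl (1-diazo-2-oxopropyl)phosphonate (1.5 equiv), K2CO3 (2.5 equiv), MeOH, 0 °C to rt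
Reagents that add atoms: dimethyl (1-diazo-2-oxopropyl)phosphonate (Ohira–Bestmann reagent), COP(=O)(OC)C(=[N+]=[N-])C(C)=O
Why: Seyferth–Gilbert homologation in the Ohira–Bestmann variant, a reaction known for lactols: in basic methanol 13 is in ring–chain equilibrium with its open hydroxy aldehyde tautomer (the species listed as 12, through which it was formed in step 9), the diazomethylphosphonate anion generated in situ adds to that carbonyl and eliminates dimethyl phosphate, and the diazoalkene loses N2 and undergoes 1,2-hydride shift to the terminal alkyne, while carbonate in methanol is mild enough that α-branched aldehydes normally keep their configuration.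

Step 11
Reactants: 1 2,4-dihydroxyacetophenone
Product: 15 1-(2,4-dihydroxy-5-iodophenyl)ethan-1-one
Conditions: ICl (1.0 equiv), AcOH, rt; recrystallisation
Reagents that add atoms: iodine monochloride, ClI
Why: Electrophilic aromatic iodination; in the acidic, non-phenolate medium substitution should go to C5, para to the chelated 2-OH and ortho to the 4-OH, and not to the crowded C3 between the two hydroxyls.

Step 12
Reactants: 14 (2S,4S)-2-[4-(benzyloxy)-2-methoxyphenyl]-4-methylhex-5-yn-2-ol; 15 1-(2,4-dihydroxy-5-iodophenyl)ethan-1-one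
Product: 17 1-[2-[(2S,4S)-4-[4-(benzyloxy)-2-methoxyphenyl]-4-hydroxypentan-2-yl]-6-hydroxy-1-benzofuran-5-yl]ethan-1-one, via alkynylphenol 16 (not isolated)
Conditions: PdCl2(PPh3)2 (5 mol%), CuI (10 mol%), Et3N (5 equiv), DMF, 70 °C
Reagents that add atoms: none
Why: Sonogashira coupling followed in the same pot by copper- and base-assisted 5-endo-dig addition of the adjacent 4-OH to the alkyne (benzofuran heteroannulation of an ortho-iodophenol); the para acetyl group makes that hydroxyl acidic enough to cyclise, the chelated 2-OH cannot reach the alkyne, and neither stereocentre is touched.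

Step 13
Reactants: 17 1-[2-[(2S,4S)-4-[4-(benzyloxy)-2-methoxyphenyl]-4-hydroxypentan-2-yl]-6-hydroxy-1-benzofuran-5-yl]ethan-1-one
Product: 18 1-[2-[(2S,4S)-4-[4-(benzyloxy)-2-methoxyphenyl]-4-hydroxypentan-2-yl]-6-(triisopropylsilyloxy)-1-benzofuran-5-yl]ethan-1-one
Conditions: TIPSCl (1.5 equiv), imidazole (3 equiv), DMAP (10 mol%), DMF, rt to 40 °C
Reagents that add atoms: chlorotriisopropylsilane, CC(C)[Si](Cl)(C(C)C)C(C)C
Why: Silylation of the only phenol; the bulky chlorosilane does not react with the tertiary alcohol, and imidazole with DMAP overcomes the hydrogen bond to the acetyl group.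

Step 14
Reactants: 18 1-[2-[(2S,4S)-4-[4-(benzyloxy)-2-methoxyphenyl]-4-hydroxypentan-2-yl]-6-(triisopropylsilyloxy)-1-benzofuran-5-yl]ethan-1-one
Product: 19 1-[2-[(2S,4S)-4-hydroxy-4-(4-hydroxy-2-methoxyphenyl)pentan-2-yl]-6-(triisopropylsilyloxy)-1-benzofuran-5-yl]ethan-1-one
Conditions: H2 (1 atm), 10% Pd/C, EtOAc, rt, stopped at full conversion
Reagents that add atoms: none
Why: Catalytic hydrogenolysis of an aryl benzyl ether, which under neutral aprotic conditions should be much faster than reduction of the benzofuran 2,3-bond, the aryl ketone or the tertiary benzylic C–O bond; the silyl ether is inert.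

Step 15
Reactants: 19 1-[2-[(2S,4S)-4-hydroxy-4-(4-hydroxy-2-methoxyphenyl)pentan-2-yl]-6-(triisopropylsilyloxy)-1-benzofuran-5-yl]ethan-1-one; 20 3-methylbut-2-enal
Product: 22 1-[2-[(2S,4S)-4-hydroxy-4-(7-methoxy-2,2-dimethyl-2H-chromen-6-yl)pentan-2-yl]-6-(triisopropylsilyloxy)-1-benzofuran-5-yl]ethan-1-one, via ortho-quinone methide 21 (not isolated)
Conditions: 20 (3 equiv, added in portions), ethylenediammonium diacetate (20 mol%), toluene, 100 °C
Reagents that add atoms: none
Why: The diammonium acetate turns prenal into an iminium ion that is attacked by the arene carbon ortho to the phenolic oxygen (Mannich/aldol-type C4a–C4 bond formation), and loss of the amine and of water gives the 1-oxatriene 21. This ortho-quinone methide closes by thermal disrotatory oxa-6π electrocyclisation, which forms O1–C2, the six-membered 2H-pyran ring and the restored arene. The closest known reaction type is the amine-salt-mediated formal [3+3] annulation of phenols with α,β-unsaturated aldehydes to 2,2-dimethyl-2H-chromenes. No stereocentre is created, since C2 bears two methyl groups, and the two existing centres are remote from all bonds made or broken. The step needs site selectivity for the ortho carbon para to methoxy over the one wedged between hydroxyl and methoxy (steric access plus para activation), chemoselectivity for this phenol over the benzofuranol (blocked as the silyl ether) and survival of the tertiary benzylic alcohol (buffered, nearly neutral medium at moderate temperature).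

Step 16
Reactants: 22 1-[2-[(2S,4S)-4-hydroxy-4-(7-methoxy-2,2-dimethyl-2H-chromen-6-yl)pentan-2-yl]-6-(triisopropylsilyloxy)-1-benzofuran-5-yl]ethan-1-one
Product: 23 1-[6-hydroxy-2-[(2S,4S)-4-hydroxy-4-(7-methoxy-2,2-dimethyl-2H-chromen-6-yl)pentan-2-yl]-1-benzofuran-5-yl]ethan-1-one
Conditions: TBAF (1.1 equiv), AcOH (1.1 equiv), THF, 0 °C
Reagents that add atoms: none
Why: Fluoride desilylation of an aryl silyl ether activated by the ortho acetyl group; acetic acid keeps the medium near neutral, and the chromene, the benzofuran and the tertiary alcohol are inert to fluoride.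

Compound list
1 | 2,4-dihydroxyacetophenone | CC(=O)c1ccc(O)cc1O | starting material
2 | 1-[4-(benzyloxy)-2-hydroxyphenyl]ethan-1-one | CC(=O)c1ccc(OCc2ccccc2)cc1O | intermediate
3 | 1-[4-(benzyloxy)-2-methoxyphenyl]ethan-1-one | CC(=O)c1ccc(OCc2ccccc2)cc1OC | intermediate
4 | (R)-1-[4-(benzyloxy)-2-methoxyphenyl]ethan-1-ol | C[C@@H](O)c1ccc(OCc2ccccc2)cc1OC | intermediate
5 | (R)-1-[4-(benzyloxy)-2-methoxyphenyl]ethyl N,N-diisopropylcarbamate | C[C@@H](OC(=O)N(C(C)C)C(C)C)c1ccc(OCc2ccccc2)cc1OC | intermediate
6 | (R)-3-bromo-2-methylpropan-1-ol | OC[C@@H](C)CBr | starting material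
7 | (R)-(3-bromo-2-methylpropoxy)(tert-butyl)dimethylsilane | CC(C)(C)[Si](C)(C)OC[C@@H](C)CBr | intermediate
8 | (S)-tert-butyldimethyl[2-methyl-3-(4,4,5,5-tetramethyl-1,3,2-dioxaborolan-2-yl)propoxy]silane | CC(C)(C)[Si](C)(C)OC[C@@H](C)CB1OC(C)(C)C(C)(C)O1 | intermediate
9 | 2-[(2R,4S)-2-[4-(benzyloxy)-2-methoxyphenyl]-5-[(tert-butyldimethylsilyl)oxy]-4-methylpentan-2-yl]-4,4,5,5-tetramethyl-1,3,2-dioxaborolane (tertiary boronic ester, not isolated) | COc1cc(OCc2ccccc2)ccc1[C@@](C)(B1OC(C)(C)C(C)(C)O1)C[C@H](C)CO[Si](C)(C)C(C)(C)C | intermediate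
10 | (2S,4S)-2-[4-(benzyloxy)-2-methoxyphenyl]-5-[(tert-butyldimethylsilyl)oxy]-4-methylpentan-2-ol | COc1cc(OCc2ccccc2)ccc1[C@@](C)(O)C[C@H](C)CO[Si](C)(C)C(C)(C)C | intermediate
11 | (2S,4S)-4-[4-(benzyloxy)-2-methoxyphenyl]-2-methylpentane-1,4-diol | COc1cc(OCc2ccccc2)ccc1[C@@](C)(O)C[C@H](C)CO | intermediate
12 | (2S,4S)-4-[4-(benzyloxy)-2-methoxyphenyl]-4-hydroxy-2-methylpentanal (hydroxy aldehyde, not isolated) | COc1cc(OCc2ccccc2)ccc1[C@@](C)(O)C[C@H](C)C=O | intermediate
13 | (3S,5S)-5-[4-(benzyloxy)-2-methoxyphenyl]-3,5-dimethyloxolan-2-ol (mixture at C2) | COc1cc(OCc2ccccc2)ccc1[C@]3(C)C[C@H](C)C(O)O3 | intermediate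
14 | (2S,4S)-2-[4-(benzyloxy)-2-methoxyphenyl]-4-methylhex-5-yn-2-ol | COc1cc(OCc2ccccc2)ccc1[C@@](C)(O)C[C@H](C)C#C | intermediate
15 | 1-(2,4-dihydroxy-5-iodophenyl)ethan-1-one | CC(=O)c1cc(I)c(O)cc1O | intermediate
16 | 1-[5-[(3S,5S)-5-[4-(benzyloxy)-2-methoxyphenyl]-5-hydroxy-3-methylhex-1-yn-1-yl]-2,4-dihydroxyphenyl]ethan-1-one (alkynylphenol, not isolated) | COc1cc(OCc2ccccc2)ccc1[C@@](C)(O)C[C@H](C)C#Cc1cc(C(C)=O)c(O)cc1O | intermediate
17 | 1-[2-[(2S,4S)-4-[4-(benzyloxy)-2-methoxyphenyl]-4-hydroxypentan-2-yl]-6-hydroxy-1-benzofuran-5-yl]ethan-1-one | COc1cc(OCc2ccccc2)ccc1[C@@](C)(O)C[C@H](C)c1cc2cc(C(C)=O)c(O)cc2o1 | intermediate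
18 | 1-[2-[(2S,4S)-4-[4-(benzyloxy)-2-methoxyphenyl]-4-hydroxypentan-2-yl]-6-(triisopropylsilyloxy)-1-benzofuran-5-yl]ethan-1-one | COc1cc(OCc2ccccc2)ccc1[C@@](C)(O)C[C@H](C)c1cc2cc(C(C)=O)c(O[Si](C(C)C)(C(C)C)C(C)C)cc2o1 | intermediate
19 | 1-[2-[(2S,4S)-4-hydroxy-4-(4-hydroxy-2-methoxyphenyl)pentan-2-yl]-6-(triisopropylsilyloxy)-1-benzofuran-5-yl]ethan-1-one | COc1cc(O)ccc1[C@@](C)(O)C[C@H](C)c1cc2cc(C(C)=O)c(O[Si](C(C)C)(C(C)C)C(C)C)cc2o1 | intermediate
20 | 3-methylbut-2-enal | CC(C)=CC=O | starting material
21 | 1-[2-[(2S,4S)-4-hydroxy-4-[6-methoxy-3-(3-methylbut-2-en-1-ylidene)-4-oxocyclohexa-1,5-dien-1-yl]pentan-2-yl]-6-(triisopropylsilyloxy)-1-benzofuran-5-yl]ethan-1-one (ortho-quinone methide, not isolated) | COC1=CC(=O)C(=CC=C(C)C)C=C1[C@@](C)(O)C[C@H](C)c1cc2cc(C(C)=O)c(O[Si](C(C)C)(C(C)C)C(C)C)cc2o1 | intermediate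
22 | 1-[2-[(2S,4S)-4-hydroxy-4-(7-methoxy-2,2-dimethyl-2H-chromen-6-yl)pentan-2-yl]-6-(triisopropylsilyloxy)-1-benzofuran-5-yl]ethan-1-one | COc1cc2c(cc1[C@@](C)(O)C[C@H](C)c1cc3cc(C(C)=O)c(O[Si](C(C)C)(C(C)C)C(C)C)cc3o1)C=CC(C)(C)O2 | intermediate
23 | 1-[6-hydroxy-2-[(2S,4S)-4-hydroxy-4-(7-methoxy-2,2-dimethyl-2H-chromen-6-yl)pentan-2-yl]-1-benzofuran-5-yl]ethan-1-one | COc1cc2c(cc1[C@@](C)(O)C[C@H](C)c1cc3cc(C(C)=O)c(O)cc3o1)C=CC(C)(C)O2 | target

Total step count: 16. Longest linear sequence: 13 steps (steps 1–4, 7–10 and 12–16, from 1 to 23).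

Steps most likely to fail

Step 15. The mono-phenol may condense only slowly, and the warm medium may cause loss of water from the tertiary carbinol, which sits para to a free hydroxyl; some attack at the position between the two oxygens is also conceivable. The fallback leaves the aldehyde condensation altogether. It sets out from 19, which would be O-alkylated with 3-chloro-3-methylbut-1-yne (CuCl2 cat., DBU, MeCN, 0 °C) to the aryl propargyl ether 1-[2-[(2S,4S)-4-hydroxy-4-[2-methoxy-4-(2-methylbut-3-yn-2-yloxy)phenyl]pentan-2-yl]-6-(triisopropylsilyloxy)-1-benzofuran-5-yl]ethan-1-one F1. Heating F1 in xylene at about 130 °C should trigger the aromatic propargyl Claisen rearrangement; the ortho-allenyl phenol so formed reaches the same ortho-quinone methide 21 by 1,5-hydrogen shift and closes, so the sequence comes back to the route at 22. No amine salt, acid or aldehyde is present, and no para-hydroxyl is free during the heating.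

Step 7. Stereochemical fidelity may erode, because boronate formation can become reversible for a very electron-rich, ortho-substituted benzylic anion, and deprotonation next to the methoxy group or at the benzyl ether CH2 may compete. The fallback gives up reagent control at the carbinol and relies on separation. It sets out from 7, which would be converted with Mg in THF into the Grignard reagent (R)-[3-(tert-butyldimethylsilyloxy)-2-methylpropyl]magnesium bromide F2. Addition of F2 to ketone 3 in the presence of anhydrous CeCl3 at −78 °C (to suppress enolisation) should give 10 together with its carbinol epimer (2R,4S)-2-[4-(benzyloxy)-2-methoxyphenyl]-5-[(tert-butyldimethylsilyl)oxy]-4-methylpentan-2-ol F3, since no useful facial bias is expected. The methyl-bearing centre is fixed by the chiral pool, so both are single enantiomers and differ as diastereomers; chromatographic separation and assignment of configuration would return the sequence to the route at 10.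

Step 10. Ring opening of the hindered lactol may be slow, and the longer the open aldehyde form sits in carbonate/methanol the more epimerisation next to the carbonyl becomes possible. The fallback replaces the diazo homologation by olefination and elimination. It sets out from 13, which would be treated with the ylide from (chloromethyl)triphenylphosphonium chloride and NaN(SiMe3)2 (THF, −78 to 0 °C; Wittig reaction of the lactol) to give the vinyl chloride (2S,4S)-2-[4-(benzyloxy)-2-methoxyphenyl]-6-chloro-4-methylhex-5-en-2-ol F4 as an E/Z mixture. Dehydrochlorination of F4 with excess LiN(iPr)2 (THF, −78 to 0 °C) and aqueous quench should then give the alkyne, and the sequence comes back to the route at 14.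

Further compounds
F1 | step 15 | 1-[2-[(2S,4S)-4-hydroxy-4-[2-methoxy-4-(2-methylbut-3-yn-2-yloxy)phenyl]pentan-2-yl]-6-(triisopropylsilyloxy)-1-benzofuran-5-yl]ethan-1-one | COc1cc(OC(C)(C)C#C)ccc1[C@@](C)(O)C[C@H](C)c1cc2cc(C(C)=O)c(O[Si](C(C)C)(C(C)C)C(C)C)cc2o1
F2 | step 7 | (R)-[3-(tert-butyldimethylsilyloxy)-2-methylpropyl]magnesium bromide | CC(C)(C)[Si](C)(C)OC[C@@H](C)C[Mg]Br
F3 | step 7 | (2R,4S)-2-[4-(benzyloxy)-2-methoxyphenyl]-5-[(tert-butyldimethylsilyl)oxy]-4-methylpentan-2-ol | COc1cc(OCc2ccccc2)ccc1[C@](C)(O)C[C@H](C)CO[Si](C)(C)C(C)(C)C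
F4 | step 10 | (2S,4S)-2-[4-(benzyloxy)-2-methoxyphenyl]-6-chloro-4-methylhex-5-en-2-ol (E/Z mixture) | COc1cc(OCc2ccccc2)ccc1[C@@](C)(O)C[C@H](C)C=CCl
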